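The earlier runs and the new flask come from a simulation from invented constants; the scatter is artificial.

If single product is made and lost by steps each first order in partner, their ratio, the selectivity factor, does not depend on partner. Flasks with equal starting material then pass through the same amounts, and partner sets the speed.

| setting | noon | dawn | spring | flask |
|---|---|---|---|---|
| starting material | 0.020 M | 0.020 M | 0.030 M | 0.020 M |
| partner | 0.030 M | 0.12 M | 0.060 M | 0.0600 M |
| remark | run made earlier | run made earlier | run made earlier |  |
| time |  |  |  | 2.0 h |

- noon (time / min: single product / %): 5.00: 13.2; 15.0: 27.6; 25.0: 33.8; 40.0: 37.2; 60.0: 39.7; 80.0: 43.3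
- dawn (time / min: single product / %): 12.0: 48.5; 25.0: 40.6; 40.0: 31.7; 50.0: 26.5; 60.0: 20.9; 80.0: 14.6
- spring (time / min: single product / %): 6.00: 25.6; 10.0: 34.1; 20.0: 42.2; 40.0: 41.1; 80.0: 38.6

(each reading ± 1 percentage point)

- the numbers in the tables scatter with a standard deviation of 1 percentage point
- a reading or a percentage of single product counts all its forms, free or not

- equivalents of partner to starting material, everything else as given, that leave most single product at 2.0 h
- the amount of single product then, in percent of the starting material charged
- the amount of single product with the amounts as given

The flask and the dawn run held the same 0.020 M of starting material. I took each one's mean partner as its excess over one equivalent, c_B − c_A, where c_B and c_A are the charges. I then defined the dawn-equivalent time τ = t(c_B − c_A)/(c_B − c_A)_dawn, the dawn time that shows what a flask shows at its own time t. For the flask, τ was 48.0 min, and between the dawn readings there I read 27.5%. Dawn's highest reading, at 12.0 min, mapped back to 1.50 equiv, the noon charge, whose last reading, at 80.0 min, was 43.3%; that was my choice for the best recipe.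

The forecast differed from mine, with 2 equiv, 40% and 36%, holding that “Lowering the partner gives less formation but less decay.”

The flask gave 29.0%, and the best recipe, 1.39 equiv, gave 41.5%.

    starting material + partner → single product + by-product (k = 1.10 /M/min)
    partner + single product → bis adduct + by-product (k = 0.370 /M/min)
    partner + bis adduct ⇌ triple product + by-product (K = 0.420, k = 0.770 /M/min)
    starting material + single product ⇌ idle adduct, settled at all times (K = 74.0 /M)
    single product ⇌ isomer of the product (K = 0.630, k = 0.0470 /min)

My reading of 27.5% stood against 29.0%. The flask ended with 47% of its partner, so the mean of its start and end was 0.0441 M, against the 0.0400 M I had used. The flask's single product moved 5 points at 0.0702 M of partner with the time held, and at 2.62 h with the partner held; τ gives these 60.3 min and 62.8 min.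

For the neighbour with 0.036 M of partner, τ was 19.2 min, where the dawn readings gave 44.1%. That flask gave 40.1%.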